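Which of these flasks ends with the greatest share of target in target plus side product?

| flask | starting material | reagent | remark | time |
|---|---|---|---|---|
| amber | 23 mM | 34.5 mM | run made earlier |  |
| blue | 32 mM | 34.5 mM | run made earlier |  |
| red | 51 mM | 34.5 mM | run made earlier |  |
| grey | 23 mM | 17 mM | run made earlier |  |
| north-east | 23 mM | 34.5 mM (in portions, 2, over 2.0 h) | first portion at the start, last at 2.0 h | 3.0 h |
| south-east | 23 mM | 34.5 mM | everything together at the start | 3.0 h |
| south | 23 mM | 34.5 mM (fed, over 2.0 h) | all else is in the flask from the start; the feed brings no volume worth counting | 3.0 h |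
| west | 23 mM (fed, over 2.0 h) | 34.5 mM | all else is in the flask from the start; the feed brings no volume worth counting | 3.0 h |

- amber (time / h: target / %, side product / %, starting material / %): 0.667: 0.2, 41.1, 14.3; 1.33: 0, 47.5, 3.0; 2.00: 0.4, 48.7, 0.7; 2.50: 1.3, 48.2, 0; 3.00: 0.7, 48.0, 0
- blue (time / h: target / %, side product / %, starting material / %): 0.200: 0.9, 22.6, 50.2; 0.333: 0.6, 30.1, 33.4; 0.667: 0, 38.3, 12.5; 1.33: 0, 43.1, 2.5; 2.50: 1.5, 46.0, 0.8
- red (time / h: target / %, side product / %, starting material / %): 0.500: 0.5, 30.8, 21.2; 1.00: 0, 36.5, 6.1; 1.33: 0.7, 37.9, 4.0; 2.00: 0.8, 38.6, 1.2; 2.50: 0.5, 38.6, 0
- grey (time / h: target / %, side product / %, starting material / %): 0.200: 0, 12.6, 59.8; 0.667: 0, 23.8, 21.4; 1.00: 0, 26.3, 12.6; 1.50: 0.3, 29.1, 5.8; 2.50: 1.1, 29.2, 0.7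

(each reading ± 0.5 percentage points)



- which flask leads in share of target in target plus side product ("all alike" within 1.5 percentage points) (north-east / south-east / south / west / all alike)
- share of target in target plus side product at the end, north-east
- share of target in target plus side product at the end, south-east
- share of target in target plus side product at the end, south
- share of target in target plus side product at the end, west

Target is faint: late in the amber run it averages 1.00%, against a scatter of 0.5 percentage points. I carry that value for every flask, so in my reckoning the share follows the side product. In amber, starting material falls to 0%, yet side product stops at 48.0%, so I read two competing routes: a loss of its own to something unseen, with lifetime τ, and a pseudo-first-order route whose rate grows with reagent level c. Let c* be the level at which they run equally, so that a share c/(c+c*) becomes side product. Amber at its mid-reaction reagent level reads c* = 31.4 mM, and grey reads 33.1 mM. Amber's early decay, less the side-product share, gives τ = 0.660 h.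

For the south flask I count ρ = 0.362, the dose number: the reagent fed during one lifetime, in units of c*. At the start south holds no reagent, so at first starting material leaves by its own route. For the middle I estimate that reagent stands at x times c* and that the lifetime is shortened to τ/(1+x), so x(1+x) = ρ and x = 0.283. By its close the feed has run for 3.03 lifetimes, longer than τ, so I expect late reagent to meet little starting material. In my reckoning side product comes to x/(1+x) = 22.0%, and the share to 4.34%. South-east repeats amber, at 2.04%, and I put west there too. North-east's first portion of 17.2 mM is close to the grey charge of 17 mM, and its last portion comes 3.03 lifetimes later, so I put north-east at grey's 3.31%. South therefore leads in my reckoning, higher than north-east.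

The forecast also names south, with 2.6% north-east, 1.6% south-east, 5% south and 1.6% west; its south stands above mine. Its ground is that “share rises as side product falls”.

The flasks give 4.64% north-east, 2.38% south-east, 8.56% south and 1.22% west, so south leads.

    starting material → intermediate A (k = 1.20 h⁻¹)
    intermediate A ⇌ intermediate B (K = 6.00, k = 0.0220 h⁻¹)
    starting material + reagent → side product (k = 51.0 M⁻¹ h⁻¹)
    reagent + intermediate A ⇌ intermediate C (K = 11.0 M⁻¹, k = 2.10 M⁻¹ h⁻¹)
    intermediate B → target (k = 0.700 h⁻¹)
    2 starting material → self-condensation product (k = 16.0 M⁻¹ h⁻¹)

South ends with side product at 18.6% against my 22.0%, and target at 1.74%, above the value I carried. The neighbouring flask is south with reagent raised to 140 mM over the same feed time. Its dose number is 1.47, which reckons side product at 44.8%; the flask holds 38.2%, with target at 1.30%. The share in this neighbouring flask is 3.30%, below the 4.64% of north-east on its charge of 34.5 mM.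

Readings and results were generated by integration for substances that don't exist, noise included.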